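# Synthesis plan for CNP0172886.1 (compound 22) by tethered O-to-C formyl transfer

Compound numbers 1–22 are those of the route below. Ring atoms follow pyran numbering: O1, C2 (methyl), C3 (formyl), C4 (acetate arm), C5 (methoxycarbonyl), C6 (enol-ether CH).

## The problem

Compound 22 has one ring, a 3,4-dihydro-2H-pyran, substituted at every carbon from C2 to C5. It carries a methyl group at C2, a formyl group at C3, an acetate arm at C4 esterified with hydroxytyrosol, and a methyl ester at C5 conjugated through C5=C6 with O1 (a vinylogous carbonate). The stereocentres C2, C3 and C4 are contiguous, (2S,3R,4R), and all-trans. C3 is α to the aldehyde and can epimerise, whereas C2 and C4 cannot, so C2 and C3 are best fixed early as a pair and made to control C4. The sensitive groups are the free catechol (oxidation, base), the aldehyde (β to O1, so base can open the ring by E1cB loss of the vinylogous carboxylate) and the enol ether (nucleophiles). Aldehyde and catechol must therefore stay masked until a final acidic step, and the saturated side-chain ester and the conjugated C5 ester must end up with different alcohols. The enabling feature is at C4: it bears the exocyclic CH2CO2R arm and, through C5, a second carbon carrying a carboxylate, so without C6 both are acetate arms and C4 is not a stereocentre. C6 is a one-carbon unit at the formate oxidation level bound to O1, so making C5–C6 from the formate of the C2 hydroxyl closes the ring and creates C4 by a choice between two diastereotopic arms.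

## Retrosynthesis

**22 ⇒ 20 (through 21).** No skeletal bond is cut. The C3 formyl group is masked as a dimethyl acetal and the catechol as an acetonide. Both fall to aqueous acid, the medium the conjugated enol ether tolerates best, whereas base, fluoride or hydrogenation would endanger C3, O1–C2 or C5=C6. The forward step must hydrolyse both masks without hydrating C5=C6; acid enolisation at C3 is harmless if, as expected, all-trans is the stable arrangement.

**20 ⇒ 17 + 19.** The acyl C–O bond of the side-chain ester is cut. Joining the catechol fragment late keeps it away from the strong base, ozone and chlorite used earlier and makes the route convergent. Acid 17 has no stereocentre α to the carboxyl, so any mild esterification will do. Alcohol 19 is one step from 18.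

**17 ⇒ 16.** The acid is traced to the dimethyl diester 16. This makes both ester groups methyl, which the symmetric precursor of the key step requires. The forward step relies on the difference between a saturated ester and a vinylogous carbonate ester.

**16 ⇒ 14 (through lactol 15).** The C5–C6 bond is cut and water is added back across C5=C6. C6 becomes the formyl carbon of a formate on the C2 oxygen and C5 the α-carbon of a methyl acetate arm.
- Cutting O1–C6 instead (formylating one arm first, then closing) offers no way to tell the arms apart.
- Cutting O1–C2 is the oxa-Michael route of Alternative 3.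
- Precursor 14 is acyclic, has only the C2 and C3 stereocentres, and carries two identical arms on a prochiral C4.
- The forward reaction must pick one arm. In the six-membered chair with the C2 methyl and C3 acetal equatorial, only one arm can close while its partner stays equatorial. The other arm would place its partner axial and nearly eclipsed with the enolate unit (A(1,3) strain). Excess base makes both arms nucleophilic in the same molecule, so the choice is made in the C–C bond-forming step.

**14 ⇒ 13 ⇒ 11 (through dialdehyde 12); 11 ⇒ 10.** The two carboxyl carbons are reconnected into the double bond of a cyclopentene. Symmetry guarantees identical arms, and the alkene hides them through the aldol and redox steps. The formate is installed on alcohol 10 before the ring is cleaved, because a free C2 hydroxyl δ to the arm esters would lactonise. The formate is thus protecting group first and reacting group later. The oxidative cleavage must spare the formate and the acetal.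

**10 ⇒ 8 ⇒ 7 (through aldehyde 9).** The acetal carbon is traced to the imide carbonyl of an aldol adduct by reduction, selective re-oxidation of the primary alcohol and acetalisation. No skeletal bond changes. The α-centre must not epimerise while the aldehyde is free.

**7 ⇒ 4 + 5; 4 ⇒ 1 + 2.** The C2–C3 bond is cut by an Evans syn-aldol. The syn relation between the C2 oxygen and the C3 branch in the open chain becomes trans-2,3 in the ring, and the (R)-auxiliary gives the required absolute sense. Acetaldehyde 5 brings C2 and its methyl; acid 1 brings C3, C4 and both arms. Only one auxiliary-controlled step has to be trusted for two stereocentres.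

## Roads not taken

**Alternative 1: De Mayo photocycloaddition, then ring switch.**
- Cut: C4–C5 and the C3–formyl bond, with the side-chain carboxyl and the C2 oxygen tied together in the β,γ-unsaturated lactone A1.
- Forward: the irradiated enol of methyl diformylacetate A2 adds across the alkene of A1, and the cyclobutanol fragments by retro-aldol to A3. No ring of the target is formed; the lactone must then be opened and the C2 hydroxyl reclosed on the formylacetate.
- Merits: two C–C bonds and the whole carbon skeleton in one step. Suprafacial addition anti to the methyl group would give the correct relative configuration from one stereocentre. The lactone carbonyl is already the side-chain carboxyl, so no ester differentiation is needed.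
- Weak points: the alkene of A1 is barely polarised, so nothing fixes which carbon receives the formyl-bearing carbon. One methyl group on a nearly flat ring gives modest facial bias. A1 slips easily into conjugation. A3 is a β-acyloxy aldehyde that can eliminate before the ring switch.
- Comparison: this road is clearly shorter. The chosen plan spends more steps but fixes regiochemistry by construction, sets two centres by an auxiliary aldol, and keeps the aldehyde masked throughout.

**Alternative 2: Achmatowicz ring expansion.**
- Cut: O1–C6, with C3 as a ketone. The precursor is the furyl carbinol A4.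
- Forward: oxidation of the furan to the cis-enedione and closure of the C2 hydroxyl on the unmasked aldehyde gives pyranone A5.
- Merits: the ring closure is reliable, and the C2 centre comes cheaply from an asymmetric reduction.
- Weak points: A5 has the wrong oxidation pattern at three ring carbons. C3 is a ketone needing one-carbon homologation, the alkene is at C4=C5 instead of C5=C6, and C6 is a lactol. C3 and C4 must then be set late on a flat ring from C2 alone, and the trisubstituted furan A4 needs its own synthesis.
- Comparison: the ring-forming step is safer than the one chosen here. The corrections after it are longer and stereochemically weaker. The chosen key step delivers every ring carbon at its final oxidation level.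

**Alternative 3: Enol oxa-Michael closure.**
- Cut: O1–C2. The precursor is the open-chain compound A6, in which C4 is the only stereocentre.
- Forward: the formylacetate enol oxygen adds 6-endo to the ethylidene enal, and C2 and C3 settle by retro-Michael and enolisation to the all-trans product A7, which is identical with 21.
- Merits: only one stereocentre needs asymmetric synthesis, and A7 is one deprotection from 22. It is probably the shortest route.
- Weak points: A6 combines an enal and a formylacetate and would have to be unveiled and used at once. The result depends on small energy differences between C2 epimers and open and closed forms. The same reversibility allows the product to reopen.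
- Comparison: if the equilibrium is one-sided, this road beats the chosen plan in step count. The chosen plan offers kinetic, equilibrium-independent control of C2 and C3 and an aldehyde that stays masked until the end.

Key step: step 8

Assumption: compounds 1, 2, 5 and 18 are taken as commercial.

## Route

Step 1
Reactants: 1 2-(cyclopent-3-en-1-yl)acetic acid; 2 (R)-4-benzyl-2-oxazolidinone
Product: 4 (R)-4-benzyl-3-[2-(cyclopent-3-en-1-yl)acetyl]oxazolidin-2-one, via mixed pivalic anhydride 3 (not isolated)
Conditions: PivCl, Et3N, THF, −20 °C; then 2, LiCl, −20 °C → rt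
Reagents that add atoms: none
Why: N-acylation of the oxazolidinone through the mixed pivalic anhydride is the standard loading of an Evans auxiliary; the isolated cyclopentene is a spectator.

Step 2
Reactants: 4 (R)-4-benzyl-3-[2-(cyclopent-3-en-1-yl)acetyl]oxazolidin-2-one; 5 acetaldehyde
Product: 7 (R)-4-benzyl-3-[(2R,3S)-2-(cyclopent-3-en-1-yl)-3-hydroxybutanoyl]oxazolidin-2-one, via dibutylboron Z-enolate 6 (not isolated)
Conditions: Bu2BOTf, i-Pr2NEt, CH2Cl2, −78 → 0 °C; MeCHO, −78 → 0 °C; pH 7 buffer, MeOH, 30% H2O2, 0 °C
Reagents that add atoms: none
Why: Evans syn-aldol reaction: the Z-boron enolate reacts through a closed Zimmerman–Traxler chair on the face away from the benzyl group, so the (R)-auxiliary sets the future C3 (α-carbon, R) and the future C2 (carbinol, S) as the 2,3-syn pair.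

Step 3
Reactants: 7 (R)-4-benzyl-3-[(2R,3S)-2-(cyclopent-3-en-1-yl)-3-hydroxybutanoyl]oxazolidin-2-one
Product: 8 (2S,3S)-2-(cyclopent-3-en-1-yl)butane-1,3-diol
Conditions: LiBH4, MeOH (1 equiv), THF, 0 °C; aq. NaOH
Reagents that add atoms: none
Why: Reductive cleavage of the auxiliary with LiBH4 at the exocyclic imide carbonyl gives the primary alcohol without epimerisation; the alkene is untouched and 2 is recovered.

Step 4
Reactants: 8 (2S,3S)-2-(cyclopent-3-en-1-yl)butane-1,3-diol
Product: 10 (2S,3R)-3-(cyclopent-3-en-1-yl)-4,4-dimethoxybutan-2-ol, via β-hydroxy aldehyde 9 (not isolated)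
Conditions: TEMPO (cat.), PhI(OAc)2, CH2Cl2, rt; then HC(OMe)3, MeOH, PPTS (cat.), rt
Reagents that add atoms: trimethyl orthoformate COC(OC)OC; methanol CO
Why: The TEMPO/PhI(OAc)2 oxidation is selective for the primary hydroxyl of a 1,3-diol, and immediate acetalisation (orthoformate as water scavenger) traps aldehyde 9 before it can epimerise at the α-carbon, dehydrate or dimerise.

Step 5
Reactants: 10 (2S,3R)-3-(cyclopent-3-en-1-yl)-4,4-dimethoxybutan-2-ol
Product: 11 (2S,3R)-3-(cyclopent-3-en-1-yl)-4,4-dimethoxybutan-2-yl formate
Conditions: AcOCHO (preformed), pyridine, CH2Cl2, 0 °C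
Reagents that add atoms: acetic formic anhydride CC(=O)OC=O
Why: O-Formylation with the mixed anhydride, in which formyl transfer is far faster than acetyl transfer; the basic medium spares the acetal, and the formate protects the C2 oxygen against δ-lactonisation until it is needed as the electrophile.

Step 6
Reactants: 11 (2S,3R)-3-(cyclopent-3-en-1-yl)-4,4-dimethoxybutan-2-yl formate
Product: 13 3-[(2R,3S)-3-(formyloxy)-1,1-dimethoxybutan-2-yl]pentanedioic acid, via dialdehyde 12 (not isolated)
Conditions: O3, CH2Cl2, −78 °C; PPh3, −78 °C → rt; then NaClO2, NaH2PO4, 2-methyl-2-butene, t-BuOH/H2O, 0 °C → rt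
Reagents that add atoms: ozone [O-][O+]=O; sodium chlorite [Na+].[O-]Cl=O
Why: Ozonolysis with reductive work-up followed by Pinnick oxidation; the alkene is the only ozone-reactive site at −78 °C, the buffered chlorite medium tolerates formate and acetal, and the symmetry of the cyclopentene makes the two arms identical.

Step 7
Reactants: 13 3-[(2R,3S)-3-(formyloxy)-1,1-dimethoxybutan-2-yl]pentanedioic acid
Product: 14 dimethyl 3-[(2R,3S)-3-(formyloxy)-1,1-dimethoxybutan-2-yl]pentanedioate
Conditions: Me3SiCHN2, PhMe/MeOH, 0 °C
Reagents that add atoms: trimethylsilyldiazomethane C[Si](C)(C)C=[N+]=[N-]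
Why: Methyl ester formation with a diazoalkane is neutral and fast, so neither the formate nor the acetal is disturbed.

Step 8
Reactants: 14 dimethyl 3-[(2R,3S)-3-(formyloxy)-1,1-dimethoxybutan-2-yl]pentanedioate
Product: 16 methyl (2S,3R,4R)-3-(dimethoxymethyl)-4-(2-methoxy-2-oxoethyl)-2-methyl-3,4-dihydro-2H-pyran-5-carboxylate, via lactol 15 (not isolated)
Conditions: LiN(SiMe3)2 (2.5 equiv), THF (0.01 M), slow addition of 14, −78 → −40 °C; AcOH, −78 °C; then PPTS (cat.), 3 Å MS, PhH, 50 °C
Reagents that add atoms: none
Why: Proposed new method: excess LiN(SiMe3)2 enolises the methyl acetate arms, and the α-carbon of one arm (future C5) adds to the formate carbonyl on the C2 oxygen (future C6) through a six-membered chair, a 6-exo-trig closure that makes the C5–C6 bond and with it the ring O1–C2–C3–C4–C5–C6 as the lithium salt of lactol 15; whether this salt persists as an ester-chelated lactolate or collapses to the open formylacetate enolate and the C2 alkoxide, the acetic acid quench returns 15 or its ring-chain tautomer, and PPTS then removes water to give the conjugated enol ether 16. The closest known reaction types are the Baker–Venkataraman O-to-C acyl transfer and the crossed Claisen formylation of ester enolates with formate esters, followed by the ordinary acid dehydration of a 2-hydroxytetrahydropyran-3-carboxylate; what has no precedent is a tethered formate choosing between two diastereotopic ester arms. C4 is the only new stereocentre that survives, and it is set by which arm reacts: with the C2 methyl and the C3 dimethoxymethyl group equatorial in the chair, closure through one arm leaves its partner equatorial, which is the all-trans (4R) arrangement of the target. Closure through the other arm would force the partner arm axial, where it is 1,3-diaxial to H-2 and almost eclipsed with the oxygen-bearing enolate carbon (A(1,3) strain), so this transition state should lie clearly higher. The step needs three selectivities: between the arms, for the intramolecular over the intermolecular formyl transfer, and for C–C bond formation over attack of the base on the formate. Excess base makes both arms nucleophilic in the same molecule, so the choice falls in the C–C bond-forming step (Curtin–Hammett conditions), slow addition of 14 at high dilution disfavours the bimolecular path, and the hindered silylamide is a poor nucleophile at −78 °C. The acetal meets only base and then a buffered pyridinium acid with 3 Å sieves that take up water but not methanol, and the C5 and C6 centres of 15 are of no consequence because both become sp2 in 16.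

Step 9
Reactants: 16 methyl (2S,3R,4R)-3-(dimethoxymethyl)-4-(2-methoxy-2-oxoethyl)-2-methyl-3,4-dihydro-2H-pyran-5-carboxylate
Product: 17 2-[(2S,3R,4R)-3-(dimethoxymethyl)-5-(methoxycarbonyl)-2-methyl-3,4-dihydro-2H-pyran-4-yl]acetic acid
Conditions: LiOH·H2O (1.2 equiv), THF/H2O, 0 °C; 1 M HCl to pH 4, 0 °C
Reagents that add atoms: lithium hydroxide [Li+].[OH-]
Why: Chemoselective saponification: the saturated methyl ester is much more electrophilic than the C5 ester, whose carbonyl is deactivated by donation from O1; with C3 still an acetal there is no E1cB path, and work-up at pH 4 spares the acetal.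

Step 10
Reactants: 18 hydroxytyrosol
Product: 19 2-(2,2-dimethyl-1,3-benzodioxol-5-yl)ethan-1-ol
Conditions: Me2C(OMe)2, TsOH·H2O (cat.), PhH, reflux through 4 Å MS; aq. work-up
Reagents that add atoms: 2,2-dimethoxypropane COC(C)(C)OC
Why: Acid-catalysed transketalisation of the catechol gives the five-membered benzodioxole; any mixed ketal formed at the primary hydroxyl is lost on aqueous work-up.

Step 11
Reactants: 17 2-[(2S,3R,4R)-3-(dimethoxymethyl)-5-(methoxycarbonyl)-2-methyl-3,4-dihydro-2H-pyran-4-yl]acetic acid; 19 2-(2,2-dimethyl-1,3-benzodioxol-5-yl)ethan-1-ol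
Product: 20 methyl (2S,3R,4R)-3-(dimethoxymethyl)-4-{2-[2-(2,2-dimethyl-1,3-benzodioxol-5-yl)ethoxy]-2-oxoethyl}-2-methyl-3,4-dihydro-2H-pyran-5-carboxylate
Conditions: DCC, DMAP (cat.), CH2Cl2, 0 °C → rt
Reagents that add atoms: none
Why: Steglich esterification of an unhindered CH2CO2H with a primary alcohol; no stereocentre is α to the activated carboxyl, so nothing can epimerise.

Step 12
Reactants: 20 methyl (2S,3R,4R)-3-(dimethoxymethyl)-4-{2-[2-(2,2-dimethyl-1,3-benzodioxol-5-yl)ethoxy]-2-oxoethyl}-2-methyl-3,4-dihydro-2H-pyran-5-carboxylate
Product: 22 methyl (2S,3R,4R)-4-{2-[2-(3,4-dihydroxyphenyl)ethoxy]-2-oxoethyl}-3-formyl-2-methyl-3,4-dihydro-2H-pyran-5-carboxylate, via aldehyde acetonide 21 (not isolated)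
Conditions: TFA/H2O (9:1), CH2Cl2, 0 °C → rt, under Ar
Reagents that add atoms: water O
Why: Acid hydrolysis removes the dimethyl acetal first and the catechol acetonide second; the β-alkoxyacrylate resists acid hydration because the ester withdraws electron density from C5, and the all-trans arrangement at C3 is expected to be the thermodynamic one, so acid enolisation should not erode it.

## Compound list

1 | 2-(cyclopent-3-en-1-yl)acetic acid | OC(=O)CC1CC=CC1 | starting material
2 | (R)-4-benzyl-2-oxazolidinone | O=C1OC[C@@H](Cc2ccccc2)N1 | starting material
3 | 2-(cyclopent-3-en-1-yl)acetic pivalic anhydride | CC(C)(C)C(=O)OC(=O)CC1CC=CC1 | intermediate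
4 | (R)-4-benzyl-3-[2-(cyclopent-3-en-1-yl)acetyl]oxazolidin-2-one | O=C(CC1CC=CC1)N1C(=O)OC[C@H]1Cc1ccccc1 | intermediate
5 | acetaldehyde | CC=O | starting material
6 | dibutylboron (Z)-enolate of 4, (R,Z)-4-benzyl-3-{2-(cyclopent-3-en-1-yl)-1-[(dibutylboranyl)oxy]ethenyl}oxazolidin-2-one | CCCCB(CCCC)O/C(=C\C1CC=CC1)N1C(=O)OC[C@H]1Cc1ccccc1 | intermediate
7 | (R)-4-benzyl-3-[(2R,3S)-2-(cyclopent-3-en-1-yl)-3-hydroxybutanoyl]oxazolidin-2-one | O[C@@H](C)[C@H](C(=O)N1C(=O)OC[C@H]1Cc1ccccc1)C1CC=CC1 | intermediate
8 | (2S,3S)-2-(cyclopent-3-en-1-yl)butane-1,3-diol | O[C@@H](C)[C@H](CO)C1CC=CC1 | intermediate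
9 | (2R,3S)-2-(cyclopent-3-en-1-yl)-3-hydroxybutanal | O[C@@H](C)[C@H](C=O)C1CC=CC1 | intermediate
10 | (2S,3R)-3-(cyclopent-3-en-1-yl)-4,4-dimethoxybutan-2-ol | O[C@@H](C)[C@H](C(OC)OC)C1CC=CC1 | intermediate
11 | (2S,3R)-3-(cyclopent-3-en-1-yl)-4,4-dimethoxybutan-2-yl formate | O=CO[C@@H](C)[C@H](C(OC)OC)C1CC=CC1 | intermediate
12 | (2S,3R)-4,4-dimethoxy-3-(1,5-dioxopentan-3-yl)butan-2-yl formate | O=CO[C@@H](C)[C@H](C(OC)OC)C(CC=O)CC=O | intermediate
13 | 3-[(2R,3S)-3-(formyloxy)-1,1-dimethoxybutan-2-yl]pentanedioic acid | O=CO[C@@H](C)[C@H](C(OC)OC)C(CC(=O)O)CC(=O)O | intermediate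
14 | dimethyl 3-[(2R,3S)-3-(formyloxy)-1,1-dimethoxybutan-2-yl]pentanedioate | O=CO[C@@H](C)[C@H](C(OC)OC)C(CC(=O)OC)CC(=O)OC | intermediate
15 | methyl (2S,3R,4R)-3-(dimethoxymethyl)-6-hydroxy-4-(2-methoxy-2-oxoethyl)-2-methyloxane-5-carboxylate (mixture at C5 and C6) | COC(=O)C1C(O)O[C@@H](C)[C@H](C(OC)OC)[C@H]1CC(=O)OC | intermediate
16 | methyl (2S,3R,4R)-3-(dimethoxymethyl)-4-(2-methoxy-2-oxoethyl)-2-methyl-3,4-dihydro-2H-pyran-5-carboxylate | COC(=O)C1=CO[C@@H](C)[C@H](C(OC)OC)[C@H]1CC(=O)OC | intermediate
17 | 2-[(2S,3R,4R)-3-(dimethoxymethyl)-5-(methoxycarbonyl)-2-methyl-3,4-dihydro-2H-pyran-4-yl]acetic acid | COC(=O)C1=CO[C@@H](C)[C@H](C(OC)OC)[C@H]1CC(=O)O | intermediate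
18 | hydroxytyrosol, 4-(2-hydroxyethyl)benzene-1,2-diol | OCCc1ccc(O)c(O)c1 | starting material
19 | 2-(2,2-dimethyl-1,3-benzodioxol-5-yl)ethan-1-ol | OCCc1ccc2OC(C)(C)Oc2c1 | intermediate
20 | methyl (2S,3R,4R)-3-(dimethoxymethyl)-4-{2-[2-(2,2-dimethyl-1,3-benzodioxol-5-yl)ethoxy]-2-oxoethyl}-2-methyl-3,4-dihydro-2H-pyran-5-carboxylate | COC(=O)C1=CO[C@@H](C)[C@H](C(OC)OC)[C@H]1CC(=O)OCCc1ccc2OC(C)(C)Oc2c1 | intermediate
21 | methyl (2S,3R,4R)-4-{2-[2-(2,2-dimethyl-1,3-benzodioxol-5-yl)ethoxy]-2-oxoethyl}-3-formyl-2-methyl-3,4-dihydro-2H-pyran-5-carboxylate | COC(=O)C1=CO[C@@H](C)[C@H](C=O)[C@H]1CC(=O)OCCc1ccc2OC(C)(C)Oc2c1 | intermediate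
22 | methyl (2S,3R,4R)-4-{2-[2-(3,4-dihydroxyphenyl)ethoxy]-2-oxoethyl}-3-formyl-2-methyl-3,4-dihydro-2H-pyran-5-carboxylate | COC(=O)C1=CO[C@@H](C)[C@H](C=O)[C@H]1CC(=O)OCCc1ccc(O)c(O)c1 | target

## Step count and risk

Total step count: 12. Longest linear sequence: 11 steps (steps 1–9, 11 and 12, from 1 to 22); step 10 is a one-step side branch.

**Step 8 (key step, proposed new method).**
- Most likely failures: weak discrimination between the two arms if enolate formation is irreversible and only one arm is enolised per molecule; loss of the formyl group to the base, followed by lactonisation of the freed C2 alkoxide; collapse of the lactolate with acyl migration onto the spectator arm; intermolecular formyl transfer.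
- Fallback (known chemistry) from 14: K2CO3 in MeOH removes the formyl group to give the hydroxy diester F1. Under equilibrating conditions (DBU cat., toluene, 60 °C, closed vessel so the liberated methanol stays) F1 lactonises on the arm that leaves every substituent equatorial, giving the δ-lactone F2. Bredereck's reagent (t-BuOCH(NMe2)2, toluene, 80 °C) condenses at the more acidic lactone α-CH2 to give the enaminone lactone F3. Anhydrous HCl in MeOH then opens the lactone to the methyl ester, and the freed C2 hydroxyl displaces dimethylamine at C6 by addition–elimination. This returns to the route at 16, with the acetal kept intact by the methanol.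

**Step 6.**
- Most likely failures: oxidation of the acetal C–H by ozone; acetal hydrolysis or acyloxy-acetal formation while the free diacid is handled; hydrolysis of the formate in the aqueous oxidation.
- Fallback from 10: silylation (TBSOTf, 2,6-lutidine) gives the silyl ether F4. Ozonolysis in methanolic NaOH (O3, NaOH, MeOH/CH2Cl2, −78 °C) converts the alkene directly into the diester F5 without a free acid. Buffered desilylation (Bu4NF, AcOH, THF, 0 °C) gives the hydroxy diester F1, which is formylated at once as in step 5. The route is rejoined at 14.

**Step 4 (and the reduction before it).**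
- Most likely failures: epimerisation at the α-carbon, retro-aldol cleavage or dehydration of the unprotected β-hydroxy aldehyde; ring-opening of the auxiliary instead of acyl cleavage in step 3 because the α-carbon is branched.
- Fallback from 7: transamidation (MeNHOMe·HCl, AlMe3, CH2Cl2) gives the Weinreb amide F6. Silylation (TESCl, imidazole) gives its triethylsilyl ether F7. Reduction with i-Bu2AlH at −78 °C gives the protected aldehyde F8. HC(OMe)3, MeOH and PPTS form the acetal and remove the silyl group in the same pot, returning to the route at 10.

**Step 9.**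
- Most likely failures: hydroxide attack on both esters, or conjugate addition at C6 with ring opening.
- Fallback from 16 and 19: direct transesterification of the saturated methyl ester with alcohol 19, catalysed by the distannoxane ClBu2SnOSnBu2Cl in toluene at reflux with removal of methanol. This arrives at 20 and bypasses 17; no new compound arises (F0).

**Step 12.**
- Most likely failures: slow cleavage of the catechol acetonide, so that long acid exposure hydrates or opens the enol ether; air oxidation of the liberated catechol.
- Fallback from 17 and unprotected 18: chemoselective Mitsunobu esterification at the primary hydroxyl (PPh3, DIAD, THF, 0 °C) gives the catechol acetal ester F9. Mild hydrolysis of the acetal alone (oxalic acid, THF/H2O, rt) then arrives at 22.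

## Further compounds

F1 | step 8 | dimethyl 3-[(2R,3S)-3-hydroxy-1,1-dimethoxybutan-2-yl]pentanedioate | O[C@@H](C)[C@H](C(OC)OC)C(CC(=O)OC)CC(=O)OC
F2 | step 8 | methyl 2-[(2S,3R,4S)-3-(dimethoxymethyl)-2-methyl-6-oxooxan-4-yl]acetate | O=C1O[C@@H](C)[C@H](C(OC)OC)[C@@H](CC(=O)OC)C1
F3 | step 8 | methyl 2-[(2S,3R,4R,5E)-3-(dimethoxymethyl)-5-[(dimethylamino)methylidene]-2-methyl-6-oxooxan-4-yl]acetate | CN(C)/C=C1/C(=O)O[C@@H](C)[C@H](C(OC)OC)[C@H]1CC(=O)OC
F4 | step 6 | tert-butyl{[(2S,3R)-3-(cyclopent-3-en-1-yl)-4,4-dimethoxybutan-2-yl]oxy}dimethylsilane | CC(C)(C)[Si](C)(C)O[C@@H](C)[C@H](C(OC)OC)C1CC=CC1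
F5 | step 6 | dimethyl 3-[(2R,3S)-3-[(tert-butyldimethylsilyl)oxy]-1,1-dimethoxybutan-2-yl]pentanedioate | CC(C)(C)[Si](C)(C)O[C@@H](C)[C@H](C(OC)OC)C(CC(=O)OC)CC(=O)OC
F6 | step 4 | (2R,3S)-2-(cyclopent-3-en-1-yl)-3-hydroxy-N-methoxy-N-methylbutanamide | O[C@@H](C)[C@H](C(=O)N(C)OC)C1CC=CC1
F7 | step 4 | (2R,3S)-2-(cyclopent-3-en-1-yl)-N-methoxy-N-methyl-3-[(triethylsilyl)oxy]butanamide | CC[Si](CC)(CC)O[C@@H](C)[C@H](C(=O)N(C)OC)C1CC=CC1
F8 | step 4 | (2R,3S)-2-(cyclopent-3-en-1-yl)-3-[(triethylsilyl)oxy]butanal | CC[Si](CC)(CC)O[C@@H](C)[C@H](C=O)C1CC=CC1
F0 | step 9 | none | none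
F9 | step 12 | methyl (2S,3R,4R)-4-{2-[2-(3,4-dihydroxyphenyl)ethoxy]-2-oxoethyl}-3-(dimethoxymethyl)-2-methyl-3,4-dihydro-2H-pyran-5-carboxylate | COC(=O)C1=CO[C@@H](C)[C@H](C(OC)OC)[C@H]1CC(=O)OCCc1ccc(O)c(O)c1
A1 | alternative 1 | (S)-6-methyl-3,6-dihydro-2H-pyran-2-one | C[C@H]1C=CCC(=O)O1
A2 | alternative 1 | methyl diformylacetate, enol form (methyl 2-formyl-3-hydroxyprop-2-enoate) | COC(=O)C(C=O)=CO
A3 | alternative 1 | methyl 2-[(4R,5R,6S)-5-formyl-6-methyl-2-oxooxan-4-yl]-3-hydroxyprop-2-enoate | C[C@@H]1OC(=O)C[C@@H](C(=CO)C(=O)OC)[C@H]1C=O
A4 | alternative 2 | methyl 4-(2-tert-butoxy-2-oxoethyl)-5-[(1S)-1-hydroxyethyl]furan-3-carboxylate | COC(=O)c1coc([C@H](C)O)c1CC(=O)OC(C)(C)C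
A5 | alternative 2 | methyl (2S)-4-(2-tert-butoxy-2-oxoethyl)-6-hydroxy-2-methyl-3-oxo-3,6-dihydro-2H-pyran-5-carboxylate | COC(=O)C1=C(CC(=O)OC(C)(C)C)C(=O)[C@H](C)OC1O
A6 | alternative 3 | 1-[2-(2,2-dimethyl-1,3-benzodioxol-5-yl)ethyl] 5-methyl (3R)-4-(hydroxymethylidene)-3-(1-oxobut-2-en-2-yl)pentanedioate | COC(=O)C(=CO)[C@H](CC(=O)OCCc1ccc2OC(C)(C)Oc2c1)C(=CC)C=O
A7 | alternative 3 | catechol acetonide of 22, identical with 21 | COC(=O)C1=CO[C@@H](C)[C@H](C=O)[C@H]1CC(=O)OCCc1ccc2OC(C)(C)Oc2c1
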